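I took one invariant into these flasks: each target uses one coupling partner, so the target, as a fraction of the starting material charged, stops at a ceiling equal to the coupling partner charge over the starting material charge.

| flask | starting material | coupling partner | base | protic impurity | remark | time |
|---|---|---|---|---|---|---|
| elm | 11 mM | 9.5 mM | 1 mM | 0.50 mM | run made earlier |  |
| birch | 21 mM | 9.5 mM | 1 mM | 0.50 mM | run made earlier |  |
| alder | 36 mM | 9.5 mM | 1 mM | 0.50 mM | run made earlier |  |
| Friday's | 10 mM | 9.50 mM | 1.00 mM | 0.500 mM |  | 2.5 min |
| Wednesday's | 40 mM | 9.50 mM | 1.00 mM | 0.500 mM |  | 2.5 min |

| run | time / s | target / % | starting material / % |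
|---|---|---|---|
| elm | 12.0 | 2 | 82 |
| elm | 40.0 | 3 | 61 |
| elm | 60.0 | 10 | 52 |
| elm | 120 | 37 | 10 |
| birch | 25.0 | 4 | 60 |
| birch | 50.0 | 11 | 35 |
| birch | 80.0 | 39 | 10 |
| birch | 120 | 43 | 2 |
| alder | 12.0 | 2 | 65 |
| alder | 40.0 | 23 | 14 |
| alder | 60.0 | 28 | 10 |
| alder | 120 | 25 | 9 |

(standard deviation of a reading: 1.5 percentage points)

- what was read earlier has a scatter of 1.5 percentage points, one standard deviation
- a reading or a percentage of target counts all its forms, free or not
- a reading of starting material is of its free form alone

- which of the two ends with the higher amount of target, in percent of the starting material charged ("neither" if they lie within 2 percentage points) (Friday's / Wednesday's / neither)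
- target at the end, in percent of the starting material charged, Friday's
- target at the end, in percent of the starting material charged, Wednesday's

The first setting is the starting material charge. By hand, raising it lowers the ceiling: 86.4% in elm, 45.2% in birch, 26.4% in alder. In the runs, elm's last reading of 37% stood below its ceiling, while alder's last two, 28% and 25%, lay either side of its own.

The second setting is time. By hand, I expected more time to add little to a flask on its ceiling. In alder, going from 60.0 s to 120 s added nothing, although 9% of the starting material was still free. For Friday's I made a rough estimate, not a bound, from elm's last reading, counting the free starting material as if it all became target, and Wednesday's got its ceiling: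

Friday's, estimate: target + starting material in elm = 47.0%, against a ceiling of 95.0%

Wednesday's: 23.8%, coupling partner charge over starting material charge

The forecast named Friday's, with 44% and 23.5%, on the ground that “the coupling partner caps the yield”. Its Friday's figure lies below my estimate.

    starting material + target ⇌ idle adduct, settled at all times (K = 120 M⁻¹)
    base + by-product ⇌ salt, settled at all times (K = 1.52 × 10⁵ M⁻¹)
    starting material + coupling partner → target + by-product (k = 0.144 M⁻¹ s⁻¹)
    starting material + protic impurity → quenched substrate (k = 302 M⁻¹ s⁻¹)
    2 starting material → self-condensation product (k = 0.523 M⁻¹ s⁻¹)
    starting material + coupling partner + by-product → target + 2 by-product (k = 4540 M⁻² s⁻¹)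

Friday's gave more, 45.4% against 23.8%. Wednesday's stood on its ceiling of 23.8% with 0% of the coupling partner left, the limiting reagent. Friday's kept 52% of its coupling partner, and its ceiling times the share spent gives 45.6%. In Friday's, self-condensation had 83% of its turnover behind it at 1.25 min, whereas the coupling with by-product reached half of its turnover later, at 2.03 min. At 2.50 min the self-condensation product held 44.0% of Friday's charge. The same flask with 0.60 mM of base kept 35% of its coupling partner, so the ceiling gives 61.7%, and it held 61.3% of target.

The numbers in the tables are simulated on assumed constants.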